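**Strategy.** The cis-fused eudesmane is disconnected at C2 of ring A. Without C2, the atoms C1–C3(=O)–C4(CH3)–C5–C10 form a cyclopentanone fused to ring B, exactly the array that a Pauson–Khand reaction assembles from a C4≡C5 alkyne, a C10=C1 alkene and CO. The key step puts C2 back: Me3SiCHN2 adds to the C3 ketone and C1 migrates, forming C1–C2 and C2–C3 and enlarging the five-membered ring to ring A in one operation. Its precursor is the cis-hydrindan-3-one lacking C2, with 10β-methyl, 7β-isopropyl and an 8α-silyl ether. The inward-facing C4 acetate is then delivered intramolecularly through an enol acetate epoxide rearrangement.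

Key step: step 9

**Remarks on the chemistry**
- Eudesmane numbering is used for all bicyclic compounds (C2 is absent in the hydrindanes). β is the face of the C10 methyl group; "5β-eudesmane" here means the cis-fused skeleton with 7β-isopropyl and 10β-methyl.
- The target is read as (3R,4S,5S,7R,10R): 3α-angeloyloxy [(Z)-2-methylbut-2-enoate], 4α-acetoxy, 4β-methyl, 5β-H, 7β-isopropyl, 10β-methyl, C8 ketone.
- The C8 silyl ether is placed α (trans to the isopropyl group) so that both ring B substituents are equatorial in step 7. This is the anti-Felkin carbinol, so it is set by reagent control in step 5.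
- A triisopropylsilyl ether is used because it must survive BF3·OEt2 (step 9) and hot acid (step 10).
- In the preferred conformer (ring B chair with equatorial isopropyl) the 4α position points under ring B. External oxidants would attack a C3=C4 π-bond from the β face, so the C4 oxygen is delivered from C3 by an acyloxy shift (step 11) and the tertiary acetate never has to be made by acylation.
- C7 is set by the auxiliary in the configuration of the target and is carried through without equilibration; the last oxidation is buffered.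
- Assumption: 2-methylallylmagnesium chloride (THF solution), (−)-Ipc2BOMe [from (+)-α-pinene], angelic acid and freshly prepared dimethyldioxirane in acetone are available reagents.

**Route**

Step 1
Reactants: 1 (R)-4-benzyl-1,3-oxazolidin-2-one; 2 3-methylbutanoyl chloride
Product: 3 (R)-4-benzyl-3-(3-methylbutanoyl)-1,3-oxazolidin-2-one
Conditions: Et3N, DMAP (cat.), CH2Cl2, 0 °C → rt
Reagents that add atoms: none
Why: DMAP-catalysed N-acylation of the oxazolidinone by the acid chloride; no stereocentre is involved.

Step 2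
Reactants: 3; 4 1-bromobut-2-yne
Product: 6 (R)-4-benzyl-3-[(2R)-2-(propan-2-yl)hex-4-ynoyl]-1,3-oxazolidin-2-one, via sodium (Z)-enolate 5 (not isolated)
Conditions: NaN(SiMe3)2, THF, −78 °C; then 4, −78 → −40 °C
Reagents that add atoms: none
Why: Evans asymmetric alkylation: the chelated (Z)-enolate is alkylated by the propargylic bromide on the face opposite the benzyl group, which sets C7 as (R).

Step 3
Reactants: 6
Product: 7 (2R)-2-(propan-2-yl)hex-4-yn-1-ol
Conditions: LiBH4, MeOH, Et2O, 0 °C
Reagents that add atoms: none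
Why: Reductive cleavage of the imide at the exocyclic carbonyl gives the primary alcohol without touching C7 and releases the auxiliary for recovery.

Step 4
Reactants: 7
Product: 8 (2R)-2-(propan-2-yl)hex-4-ynal
Conditions: Dess–Martin periodinane, NaHCO3, CH2Cl2, 0 °C → rt
Reagents that add atoms: none
Why: Dess–Martin oxidation under buffered, non-basic conditions should keep the α-stereocentre C7 intact; the aldehyde is used crude.

Step 5
Reactants: 8; 9 2-methylallylmagnesium chloride
Product: 11 (4S,5R)-2-methyl-5-(propan-2-yl)non-1-en-7-yn-4-ol, via B-(2-methylallyl)diisopinocampheylborane 10 (not isolated)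
Conditions: 9, (−)-Ipc2BOMe, Et2O, −78 °C → rt; then 8, Et2O, −78 °C; NaOH, H2O2, 0 °C → rt
Reagents that add atoms: none
Why: Brown methallylboration through a chair-like six-membered transition state; the isopinocampheyl groups from (+)-α-pinene direct the allyl unit to the Si face of the aldehyde and should override the weak Felkin bias of C7, giving the (S)-carbinol C8 (8α, anti-Felkin).

Step 6
Reactants: 11
Product: 12 triisopropyl{[(4S,5R)-2-methyl-5-(propan-2-yl)non-1-en-7-yn-4-yl]oxy}silane
Conditions: iPr3SiOTf, 2,6-lutidine, CH2Cl2, −78 → 0 °C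
Reagents that add atoms: triisopropylsilyl trifluoromethanesulfonate, CC(C)[Si](C(C)C)(C(C)C)OS(=O)(=O)C(F)(F)F
Why: The silyl triflate silylates the hindered secondary alcohol; the bulky, acid-stable ether also reinforces the equatorial preference at C8 in step 7.

Step 7
Reactants: 12
Product: 13 (5R,6S,7aS)-3,7a-dimethyl-5-(propan-2-yl)-6-(triisopropylsilyloxy)-1,4,5,6,7,7a-hexahydro-2H-inden-2-one (C3 ketone conjugated to C4=C5; 10β-methyl, 7β-isopropyl, 8α-silyloxy)
Conditions: Co2(CO)8 (0.2 equiv), tetramethylthiourea (1.2 equiv), CO (1 atm), PhMe, 70 °C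
Reagents that add atoms: carbon monoxide, [C-]#[O+]
Why: Intramolecular Pauson–Khand reaction of a 1,7-enyne with a 1,1-disubstituted alkene: alkyne C4≡C5, alkene C10=C1 and CO give the cyclopentenone while the C5–C10 bond closes ring B through a chair with the C7 isopropyl and C8 silyloxy groups equatorial, which makes the new angular methyl axial and cis to the isopropyl group (10β).

Step 8
Reactants: 13
Product: 14 (3S,3aR,5R,6S,7aS)-3,7a-dimethyl-5-(propan-2-yl)-6-(triisopropylsilyloxy)octahydro-2H-inden-2-one (cis-fused hydrindan-3-one lacking C2; 5β-H, 4β-H, 10β-methyl)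
Conditions: H2 (1 atm), 10% Pd/C, EtOAc, rt
Reagents that add atoms: none
Why: Heterogeneous hydrogenation of the tetrasubstituted enone should deliver both hydrogens to the β face, the α face of C5 being screened by ring B (axial H-7 and H-9); this gives the cis ring fusion usual for angular-methyl hydrindenones, and the C4 centre formed here is not retained later.

Step 9
Reactants: 14; 15 (trimethylsilyl)diazomethane
Product: 17 8α-(triisopropylsilyloxy)-5β-eudesman-3-one, via α-silyl ketone 16 (not isolated)
Conditions: 15 (2 M in hexanes, 1.2 equiv), BF3·OEt2 (1.2 equiv), CH2Cl2, −78 → −40 °C; then 1 M HCl, THF, 0 °C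
Reagents that add atoms: none
Why: BF3 activates the C3 carbonyl, the diazo carbon of 15 adds to it, and in the resulting β-oxido diazonium ion the C1–C3 bond antiperiplanar to the leaving N2 shifts to the new carbon, which becomes C2 bonded to C1 and C3; acidic work-up removes the silyl group from α-silyl ketone 16. The reaction type is the Lewis-acid-promoted trimethylsilyldiazomethane homologation of cycloalkanones (a Tiffeneau–Demjanov-type one-carbon ring expansion), known for cyclopentanone-to-cyclohexanone enlargement with migration of the less substituted α-carbon. Ring A is closed by ring enlargement, a 1,2-shift of C1 within the tetrahedral adduct (C1–C2 and C2–C3 formed, C1–C3 broken), not by an exo or endo cyclisation. No stereocentre is created in the product: the silyl-bearing C2 is transient, C5, C7, C8 and C10 are not involved, and epimerisation at C4 would be harmless because C4 becomes sp2 in step 10. The step needs migration of the C1 methylene in preference to the C4 methine and a single insertion: C4 carries a methyl group and the ring-fusion carbon C5, so the bulky Me3Si group of the adduct should turn away from it and leave C1 anti to N2, and α-silyl ketone 16 is too hindered to take up a second diazoalkane at low temperature with 15 near one equivalent.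

Step 10
Reactants: 17
Product: 18 3-acetoxy-8α-(triisopropylsilyloxy)-5β-eudesm-3-ene
Conditions: isopropenyl acetate, TsOH·H2O (cat.), reflux
Reagents that add atoms: isopropenyl acetate, CC(=C)OC(C)=O
Why: Acid-catalysed enol acetylation under equilibrating conditions should give the more substituted C3=C4 enol acetate, the direction in which cis-fused 3-ketones of this type enolise; C4 becomes planar.

Step 11
Reactants: 18
Product: 20 4α-acetoxy-8α-(triisopropylsilyloxy)-5β-eudesman-3-one, via epoxy acetate 19 (not isolated)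
Conditions: dimethyldioxirane, acetone, 0 °C; evaporate; then PhMe, 110 °C
Reagents that add atoms: dimethyldioxirane, CC1(C)OO1
Why: Epoxidation of the enol acetate from the open β face, then thermal enol ester epoxide rearrangement: the 3α-acetoxy group shifts to C4 with inversion while the epoxide oxygen becomes the C3 carbonyl, so the acetate is delivered intramolecularly to the concave α face and the methyl group turns to β.

Step 12
Reactants: 20
Product: 21 4α-acetoxy-8α-(triisopropylsilyloxy)-5β-eudesman-3α-ol
Conditions: NaBH4, CeCl3·7H2O, MeOH, −78 °C; AcOH quench at −78 °C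
Reagents that add atoms: none
Why: Hydride should attack C3 along the axial trajectory from the open β face, anti to the axial C4–O bond, giving the equatorial 3α-alcohol cis to the acetate (the usual outcome for cis-fused 3-ketones); low temperature and the acidic quench are meant to suppress acetyl migration to O3.

Step 13
Reactants: 21; 22 angelic acid
Product: 24 4α-acetoxy-3α-angeloyloxy-8α-(triisopropylsilyloxy)-5β-eudesmane, via mixed anhydride 23 (not isolated)
Conditions: 22, 2,4,6-Cl3C6H2COCl, Et3N, PhMe, rt; then 21, PhMe, 80 °C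
Reagents that add atoms: none
Why: Yamaguchi-type esterification through the angelic 2,4,6-trichlorobenzoic mixed anhydride without DMAP, conditions under which the (Z)-double bond should not isomerise to the tiglate; the equatorial 3α-hydroxyl is the only free alcohol.

Step 14
Reactants: 24
Product: 25 4α-acetoxy-3α-angeloyloxy-5β-eudesman-8α-ol
Conditions: HF·pyridine, pyridine, THF, 0 °C → rt
Reagents that add atoms: none
Why: Fluoride cleavage of the silyl ether under mildly acidic conditions that leave both esters and the angelate geometry untouched.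

Step 15
Reactants: 25
Product: 26 4α-acetoxy-3α-angeloyloxy-5β-eudesman-8-one (target)
Conditions: Dess–Martin periodinane, NaHCO3, CH2Cl2, rt
Reagents that add atoms: none
Why: Buffered Dess–Martin oxidation of the 8α-alcohol to the C8 ketone without enolisation toward C7.

**Compound list**

1 | (R)-4-benzyl-1,3-oxazolidin-2-one | O=C1N[C@H](Cc2ccccc2)CO1 | starting material
2 | 3-methylbutanoyl chloride | CC(C)CC(Cl)=O | starting material
3 | (R)-4-benzyl-3-(3-methylbutanoyl)-1,3-oxazolidin-2-one | CC(C)CC(=O)N1[C@H](Cc2ccccc2)COC1=O | intermediate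
4 | 1-bromobut-2-yne | CC#CCBr | starting material
5 | sodium (Z)-enolate of 3 | [Na+].[O-]/C(=C\C(C)C)N1[C@H](Cc2ccccc2)COC1=O | intermediate (not isolated)
6 | (R)-4-benzyl-3-[(2R)-2-(propan-2-yl)hex-4-ynoyl]-1,3-oxazolidin-2-one | CC#CC[C@H](C(C)C)C(=O)N1[C@H](Cc2ccccc2)COC1=O | intermediate
7 | (2R)-2-(propan-2-yl)hex-4-yn-1-ol | CC#CC[C@H](C(C)C)CO | intermediate
8 | (2R)-2-(propan-2-yl)hex-4-ynal | CC#CC[C@H](C(C)C)C=O | intermediate
9 | 2-methylallylmagnesium chloride | C=C(C)C[Mg]Cl | starting material
10 | B-(2-methylallyl)diisopinocampheylborane, isopinocampheyl groups from (+)-α-pinene | C=C(C)CB([C@@H]1C[C@@H]2C[C@H]([C@H]1C)C2(C)C)[C@@H]1C[C@@H]2C[C@H]([C@H]1C)C2(C)C | intermediate (not isolated)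
11 | (4S,5R)-2-methyl-5-(propan-2-yl)non-1-en-7-yn-4-ol | C=C(C)C[C@H](O)[C@@H](C(C)C)CC#CC | intermediate
12 | triisopropylsilyl ether of 11 | C=C(C)C[C@H](O[Si](C(C)C)(C(C)C)C(C)C)[C@@H](C(C)C)CC#CC | intermediate
13 | (5R,6S,7aS)-3,7a-dimethyl-5-(propan-2-yl)-6-(triisopropylsilyloxy)-1,4,5,6,7,7a-hexahydro-2H-inden-2-one | O=C1C[C@]2(C)C[C@H](O[Si](C(C)C)(C(C)C)C(C)C)[C@@H](C(C)C)CC2=C1C | intermediate
14 | (3S,3aR,5R,6S,7aS)-3,7a-dimethyl-5-(propan-2-yl)-6-(triisopropylsilyloxy)octahydro-2H-inden-2-one (cis-hydrindan-3-one lacking C2) | O=C1C[C@]2(C)C[C@H](O[Si](C(C)C)(C(C)C)C(C)C)[C@@H](C(C)C)C[C@@H]2[C@@H]1C | intermediate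
15 | (trimethylsilyl)diazomethane | C[Si](C)(C)C=[N+]=[N-] | starting material
16 | 2-(trimethylsilyl)-8α-(triisopropylsilyloxy)-5β-eudesman-3-one (C2 configuration undefined) | O=C1C([Si](C)(C)C)C[C@]2(C)C[C@H](O[Si](C(C)C)(C(C)C)C(C)C)[C@@H](C(C)C)C[C@@H]2[C@@H]1C | intermediate (not isolated)
17 | 8α-(triisopropylsilyloxy)-5β-eudesman-3-one (4α-methyl as formed; C4 not critical) | O=C1CC[C@]2(C)C[C@H](O[Si](C(C)C)(C(C)C)C(C)C)[C@@H](C(C)C)C[C@@H]2[C@@H]1C | intermediate
18 | 3-acetoxy-8α-(triisopropylsilyloxy)-5β-eudesm-3-ene | CC1=C(OC(C)=O)CC[C@]2(C)C[C@H](O[Si](C(C)C)(C(C)C)C(C)C)[C@@H](C(C)C)C[C@H]12 | intermediate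
19 | 3α-acetoxy-3β,4β-epoxy-8α-(triisopropylsilyloxy)-5β-eudesmane | CC(=O)O[C@]1(O2)CC[C@]3(C)C[C@H](O[Si](C(C)C)(C(C)C)C(C)C)[C@@H](C(C)C)C[C@@H]3[C@]12C | intermediate (not isolated)
20 | 4α-acetoxy-8α-(triisopropylsilyloxy)-5β-eudesman-3-one (4β-methyl) | O=C1CC[C@]2(C)C[C@H](O[Si](C(C)C)(C(C)C)C(C)C)[C@@H](C(C)C)C[C@@H]2[C@]1(C)OC(C)=O | intermediate
21 | 4α-acetoxy-8α-(triisopropylsilyloxy)-5β-eudesman-3α-ol | O[C@@H]1CC[C@]2(C)C[C@H](O[Si](C(C)C)(C(C)C)C(C)C)[C@@H](C(C)C)C[C@@H]2[C@]1(C)OC(C)=O | intermediate
22 | angelic acid, (Z)-2-methylbut-2-enoic acid | C/C=C(/C)C(=O)O | starting material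
23 | angelic 2,4,6-trichlorobenzoic anhydride | C/C=C(/C)C(=O)OC(=O)c1c(Cl)cc(Cl)cc1Cl | intermediate (not isolated)
24 | 4α-acetoxy-3α-angeloyloxy-8α-(triisopropylsilyloxy)-5β-eudesmane | C/C=C(/C)C(=O)O[C@@H]1CC[C@]2(C)C[C@H](O[Si](C(C)C)(C(C)C)C(C)C)[C@@H](C(C)C)C[C@@H]2[C@]1(C)OC(C)=O | intermediate
25 | 4α-acetoxy-3α-angeloyloxy-5β-eudesman-8α-ol | C/C=C(/C)C(=O)O[C@@H]1CC[C@]2(C)C[C@H](O)[C@@H](C(C)C)C[C@@H]2[C@]1(C)OC(C)=O | intermediate
26 | 4α-acetoxy-3α-angeloyloxy-5β-eudesman-8-one, (3R,4S,5S,7R,10R) | C/C=C(/C)C(=O)O[C@@H]1CC[C@]2(C)CC(=O)[C@@H](C(C)C)C[C@@H]2[C@]1(C)OC(C)=O | target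

**Step count and risks**

Total: 15 steps. Longest linear sequence: 15 steps (1 → 26).

Steps most likely to fail:

1. Step 9. Possible failure: the C4 methine shifts in competition with the C1 methylene, or the new cyclohexanone takes up a second carbon. Fallback (sets out from 14, returns at 17): kinetic deprotonation of 14 at the C1 methylene with LiN(iPr)2 and trapping with Me3SiCl gives the silyl enol ether F1. Cyclopropanation with Et2Zn/CH2I2 gives the siloxycyclopropane F2. FeCl3 in DMF opens the C1–C3 bond to the ring-enlarged β-chloro ketone F3, from which NaOAc in MeOH eliminates HCl to the enone F4. Hydrogenation of F4 over Pd/C gives 17. The site of insertion is then fixed by the kinetic enolisation and not by a migratory preference.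

2. Step 7. Possible failure: the 1,1-disubstituted alkene inserts too slowly into the cobalt–alkyne complex, or the facial preference at C10 erodes. Fallback (sets out from 8, returns at 14), which takes the quaternary centre out of the cyclocarbonylation: allylboration of 8 with B-allyldiisopinocampheylborane of the same pinene series gives the homoallylic alcohol F5, and iPr3SiOTf gives its silyl ether F6. The same cobalt-catalysed cyclocarbonylation, now with a monosubstituted alkene, gives the bicyclic enone F7 with hydrogen at C10, and hydrogenation gives the cis-hydrindanone F8. Kinetic silylation at C1 (LiN(iPr)2, Me3SiCl) gives the silyl enol ether F9, and Saegusa oxidation with Pd(OAc)2 gives the C1=C10 enone F10. Conjugate addition of Me2CuLi with Me3SiCl places the angular methyl group on C10 cis to H-5 and gives 14.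

3. Step 11. Possible failure: acid-triggered opening of the epoxy acetate at C3, which would transfer the acetyl group with retention (4β-acetate), or hydrolysis to the ketol. Fallback (sets out from 17, returns at 21): bromination of 17 with PhNMe3Br3 in THF at the more substituted α-carbon gives the 4β-bromo ketone F11. NaBH4 gives the 3α-bromohydrin F12, and Ac2O/pyridine gives the bromo acetate F13. AgOAc in wet acetic acid ionises the tertiary bromide with participation of the 3α-acetoxy group, and water opens the cis-fused acetoxonium ion to the axial C4 acetate and the free 3α-hydroxyl, which is 21.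

**Further compounds**

F1 | step 9 | trimethylsilyl enol ether of 14 (C1=C3) | C[Si](C)(C)OC1=C[C@]2(C)C[C@H](O[Si](C(C)C)(C(C)C)C(C)C)[C@@H](C(C)C)C[C@@H]2[C@@H]1C
F2 | step 9 | siloxycyclopropane from F1 (CH2 bridging C1 and C3; new centres undefined) | C[Si](C)(C)OC13CC3[C@]2(C)C[C@H](O[Si](C(C)C)(C(C)C)C(C)C)[C@@H](C(C)C)C[C@@H]2[C@@H]1C
F3 | step 9 | 1-chloro-8α-(triisopropylsilyloxy)-5β-eudesman-3-one (C1 undefined) | O=C1CC(Cl)[C@]2(C)C[C@H](O[Si](C(C)C)(C(C)C)C(C)C)[C@@H](C(C)C)C[C@@H]2[C@@H]1C
F4 | step 9 | 8α-(triisopropylsilyloxy)-5β-eudesm-1-en-3-one | O=C1C=C[C@]2(C)C[C@H](O[Si](C(C)C)(C(C)C)C(C)C)[C@@H](C(C)C)C[C@@H]2[C@@H]1C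
F5 | step 7 | (4S,5R)-5-(propan-2-yl)non-1-en-7-yn-4-ol | C=CC[C@H](O)[C@@H](C(C)C)CC#CC
F6 | step 7 | triisopropylsilyl ether of F5 | C=CC[C@H](O[Si](C(C)C)(C(C)C)C(C)C)[C@@H](C(C)C)CC#CC
F7 | step 7 | 10-demethyl analogue of 13 (10β-H) | O=C1C[C@@H]2C[C@H](O[Si](C(C)C)(C(C)C)C(C)C)[C@@H](C(C)C)CC2=C1C
F8 | step 7 | 10-demethyl analogue of 14 (cis-fused; 5β-H, 10β-H) | O=C1C[C@@H]2C[C@H](O[Si](C(C)C)(C(C)C)C(C)C)[C@@H](C(C)C)C[C@@H]2[C@@H]1C
F9 | step 7 | trimethylsilyl enol ether of F8 (C1=C3) | C[Si](C)(C)OC1=C[C@@H]2C[C@H](O[Si](C(C)C)(C(C)C)C(C)C)[C@@H](C(C)C)C[C@@H]2[C@@H]1C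
F10 | step 7 | C1=C10 enone (10-demethyl, 5β-H, 4α-methyl) | O=C1C=C2C[C@H](O[Si](C(C)C)(C(C)C)C(C)C)[C@@H](C(C)C)C[C@@H]2[C@@H]1C
F11 | step 11 | 4β-bromo-8α-(triisopropylsilyloxy)-5β-eudesman-3-one | O=C1CC[C@]2(C)C[C@H](O[Si](C(C)C)(C(C)C)C(C)C)[C@@H](C(C)C)C[C@@H]2[C@@]1(C)Br
F12 | step 11 | 4β-bromo-8α-(triisopropylsilyloxy)-5β-eudesman-3α-ol | O[C@@H]1CC[C@]2(C)C[C@H](O[Si](C(C)C)(C(C)C)C(C)C)[C@@H](C(C)C)C[C@@H]2[C@@]1(C)Br
F13 | step 11 | 3α-acetoxy-4β-bromo-8α-(triisopropylsilyloxy)-5β-eudesmane | CC(=O)O[C@@H]1CC[C@]2(C)C[C@H](O[Si](C(C)C)(C(C)C)C(C)C)[C@@H](C(C)C)C[C@@H]2[C@@]1(C)Br
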